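**Plan**

1. Locants: C-α is the carbinol carbon, C-β the benzylic CH2, ring B the anisyl ring, ring A (C1'–C6') the acyl-bearing ring. The retrosynthesis first cuts the O–Si bond of a C-α triethylsilyl ether, then the ring-A bonds C1'–C2' and C5'–C6'.
2. The enabling feature is the ring-A pattern: acyl at C1', OMe at C2', OH at C4', prenyl at C5', H at C3' and C6'. C2'–C5' with the two meta oxygens form a 1,1-dimethoxy-3-silyloxy diene carrying the prenyl group at its terminus; C1' and the unsubstituted C6' are the two carbons of a terminal ynone.
3. Forward: the ynone (C-α, C-β and ring B) is built in four linear steps from O-methyl-L-tyrosine; the diene is built in three steps from 5-methylhex-4-enoic acid and 1,1-dimethoxyethene.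
4. The two fragments are joined in the cycloaddition, which forms ring A, the only ring made in the route; one desilylation then gives the target.
5. The single stereocentre (C-α, S) comes from the amino acid by diazotisation with retention and is carried through unchanged; no stereocentre is created later.

Key step: step 8

Assumption: 5-methylhex-4-enoic acid is treated as purchasable; it is otherwise accessible by Johnson–Claisen rearrangement of 2-methylbut-3-en-2-ol with triethyl orthoacetate followed by saponification.

**Route**

Step 1
Reactants: 1 O-methyl-L-tyrosine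
Product: 2 (S)-2-hydroxy-3-(4-methoxyphenyl)propanoic acid
Conditions: NaNO2, 0.5 M aq. H2SO4, 0 °C → rt
Reagents that add atoms: water, O
Why: Diazotisation of an α-amino acid, in which the carboxylate expels N2 to form an α-lactone that water reopens, so two inversions add up to retention and the (S)-carbinol centre is taken from the chiral pool.

Step 2
Reactants: 2 (S)-2-hydroxy-3-(4-methoxyphenyl)propanoic acid
Product: 3 (S)-2-hydroxy-N-methoxy-3-(4-methoxyphenyl)-N-methylpropanamide
Conditions: MeNHOMe·HCl, EDC·HCl, HOBt, N-methylmorpholine, CH2Cl2, 0 °C → rt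
Reagents that add atoms: N,O-dimethylhydroxylamine hydrochloride, CNOC.Cl
Why: Carbodiimide/HOBt amide coupling to a Weinreb amide, in which the amine should intercept the active ester much faster than the hindered secondary hydroxyl does, so the free α-hydroxy acid can be used directly.

Step 3
Reactants: 3 (S)-2-hydroxy-N-methoxy-3-(4-methoxyphenyl)-N-methylpropanamide
Product: 4 (S)-N-methoxy-3-(4-methoxyphenyl)-N-methyl-2-(triethylsilyloxy)propanamide
Conditions: TESCl, imidazole, DMF, 0 °C → rt
Reagents that add atoms: chlorotriethylsilane, CC[Si](Cl)(CC)CC
Why: Imidazole-mediated silylation of a secondary alcohol gives a triethylsilyl ether that tolerates Grignard addition and neutral heating yet can be removed later without base.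

Step 4
Reactants: 4 (S)-N-methoxy-3-(4-methoxyphenyl)-N-methyl-2-(triethylsilyloxy)propanamide, 5 ethynylmagnesium bromide
Product: 6 (S)-5-(4-methoxyphenyl)-4-(triethylsilyloxy)pent-1-yn-3-one
Conditions: 5 (0.5 M in THF, 2.5 equiv), THF, −20 → 0 °C; inverse quench into cold aq. NaHSO4
Reagents that add atoms: none
Why: Weinreb ketone synthesis, in which the chelated tetrahedral adduct prevents over-addition and survives until the quench, the α-silyloxy centre is not enolised at low temperature, and the acidic inverse quench protonates the released amine before it can add to the ynone.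

Step 5
Reactants: 7 5-methylhex-4-enoic acid
Product: 8 5-methylhex-4-enoyl chloride
Conditions: (COCl)2, cat. DMF, CH2Cl2, 0 °C → rt; concentrate, use crude
Reagents that add atoms: oxalyl chloride, O=C(Cl)C(=O)Cl
Why: DMF-catalysed acid chloride formation under mild conditions that should leave the trisubstituted alkene untouched.

Step 6
Reactants: 8 5-methylhex-4-enoyl chloride, 9 1,1-dimethoxyethene
Product: 10 1,1-dimethoxy-7-methylocta-1,6-dien-3-one
Conditions: 9 (2.2 equiv), Et2O, 0 °C → rt
Reagents that add atoms: none
Why: C-acylation of a ketene acetal at its nucleophilic β-carbon followed by loss of HCl, which the second equivalent of the ketene acetal absorbs as methyl acetate and chloromethane; the product is a vinylogous carbonate and is deactivated toward a second acylation.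

Step 7
Reactants: 10 1,1-dimethoxy-7-methylocta-1,6-dien-3-one
Product: 11 (3Z)-1,1-dimethoxy-7-methyl-3-(trimethylsilyloxy)octa-1,3,6-triene
Conditions: TMSOTf, Et3N, Et2O, 0 °C; pentane extraction under argon, use directly
Reagents that add atoms: trimethylsilyl trifluoromethanesulfonate, C[Si](C)(C)OS(=O)(=O)C(F)(F)F
Why: Soft enolisation and O-silylation of the ketone can only go toward C4, the sole enolisable position, and amine/silyl triflate conditions should favour the (Z)-silyl dienol ether, which places the alkyl chain on the outside of the s-cis diene.

Step 8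
Reactants: 6 (S)-5-(4-methoxyphenyl)-4-(triethylsilyloxy)pent-1-yn-3-one, 11 (3Z)-1,1-dimethoxy-7-methyl-3-(trimethylsilyloxy)octa-1,3,6-triene
Product: 14 (S)-1-[4-hydroxy-2-methoxy-5-(3-methylbut-2-enyl)phenyl]-3-(4-methoxyphenyl)-2-(triethylsilyloxy)propan-1-one, via cyclohexadiene ketal cycloadduct 12 (not isolated), via aryl trimethylsilyl ether 13 (not isolated)
Conditions: 11 (1.5 equiv), PhMe, rt → 60 °C; then 5% aq. citric acid, THF, 0 °C
Reagents that add atoms: none
Why: The donor-substituted diene 11 and the electron-poor terminal ynone 6 should combine in a concerted but asynchronous normal-demand Diels–Alder reaction in which the nucleophilic C4 of the diene leads bonding to the alkyne terminus (C5'–C6') while C1 closes onto the acyl-bearing carbon (C1'–C2'), giving cyclohexa-1,4-diene ketal 12; 1,4-elimination of methanol then aromatises the ring to 13 and mild aqueous acid frees the phenol. The closest known reaction type is the cycloaddition–aromatisation of 1,1-dialkoxy-3-silyloxybuta-1,3-dienes with acetylenic esters and ketones to 4-hydroxy-2-alkoxyaryl carbonyl compounds, applied here to a 4-alkyl diene and an α-silyloxy ynone. Ring A is closed by intermolecular [4+2] cycloaddition, both ring bonds forming in the same step from two acyclic partners. No stereocentre remains from the step, since the sp3 carbon created at C5' becomes planar on aromatisation, and C-α keeps its (S)-configuration because it lies outside the reacting π-system in a neutral, aprotic medium. The step needs regioselectivity (methoxy ortho and prenyl meta to the acyl group), which the matched polarisation secures because both oxygen donors make C4 the nucleophilic diene terminus and the carbonyl makes the alkyne terminus the electrophilic site; it also needs chemoselectivity, which follows from the conjugated alkyne being far more dienophilic than the isolated trisubstituted alkenes. Either geometric isomer of the silyl enol ether would converge on the same arene.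

Step 9
Reactants: 14 (S)-1-[4-hydroxy-2-methoxy-5-(3-methylbut-2-enyl)phenyl]-3-(4-methoxyphenyl)-2-(triethylsilyloxy)propan-1-one
Product: 15 lespeflorin C4, (S)-2-hydroxy-1-[4-hydroxy-2-methoxy-5-(3-methylbut-2-enyl)phenyl]-3-(4-methoxyphenyl)propan-1-one
Conditions: HF·pyridine, pyridine, THF, 0 °C
Reagents that add atoms: none
Why: Fluoride cleavage of a secondary triethylsilyl ether under buffered, weakly acidic conditions, which should avoid enolisation of the α-hydroxy aryl ketone (no epimerisation or α-ketol shift) and are too mild to cyclise the ortho-prenylphenol to a chroman.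

**Compound list**

1 | O-methyl-L-tyrosine, (S)-2-amino-3-(4-methoxyphenyl)propanoic acid | COc1ccc(C[C@H](N)C(=O)O)cc1 | starting material
2 | (S)-2-hydroxy-3-(4-methoxyphenyl)propanoic acid | COc1ccc(C[C@H](O)C(=O)O)cc1 | intermediate
3 | (S)-2-hydroxy-N-methoxy-3-(4-methoxyphenyl)-N-methylpropanamide | COc1ccc(C[C@H](O)C(=O)N(C)OC)cc1 | intermediate
4 | (S)-N-methoxy-3-(4-methoxyphenyl)-N-methyl-2-(triethylsilyloxy)propanamide | COc1ccc(C[C@H](O[Si](CC)(CC)CC)C(=O)N(C)OC)cc1 | intermediate
5 | ethynylmagnesium bromide | C#C[Mg]Br | starting material
6 | (S)-5-(4-methoxyphenyl)-4-(triethylsilyloxy)pent-1-yn-3-one | COc1ccc(C[C@H](O[Si](CC)(CC)CC)C(=O)C#C)cc1 | intermediate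
7 | 5-methylhex-4-enoic acid | CC(C)=CCCC(=O)O | starting material
8 | 5-methylhex-4-enoyl chloride | CC(C)=CCCC(=O)Cl | intermediate
9 | 1,1-dimethoxyethene | C=C(OC)OC | starting material
10 | 1,1-dimethoxy-7-methylocta-1,6-dien-3-one | COC(OC)=CC(=O)CCC=C(C)C | intermediate
11 | (3Z)-1,1-dimethoxy-7-methyl-3-(trimethylsilyloxy)octa-1,3,6-triene | COC(OC)=C/C(O[Si](C)(C)C)=C/CC=C(C)C | intermediate
12 | (2S)-1-[6,6-dimethoxy-3-(3-methylbut-2-enyl)-4-(trimethylsilyloxy)cyclohexa-1,4-dien-1-yl]-3-(4-methoxyphenyl)-2-(triethylsilyloxy)propan-1-one, epimers at ring C3, formed in the flask and not isolated | COc1ccc(C[C@H](O[Si](CC)(CC)CC)C(=O)C2=CC(CC=C(C)C)C(O[Si](C)(C)C)=CC2(OC)OC)cc1 | intermediate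
13 | (S)-1-[2-methoxy-5-(3-methylbut-2-enyl)-4-(trimethylsilyloxy)phenyl]-3-(4-methoxyphenyl)-2-(triethylsilyloxy)propan-1-one, formed in the flask and not isolated | COc1ccc(C[C@H](O[Si](CC)(CC)CC)C(=O)c2cc(CC=C(C)C)c(O[Si](C)(C)C)cc2OC)cc1 | intermediate
14 | (S)-1-[4-hydroxy-2-methoxy-5-(3-methylbut-2-enyl)phenyl]-3-(4-methoxyphenyl)-2-(triethylsilyloxy)propan-1-one, the C-α triethylsilyl ether of lespeflorin C4 | COc1ccc(C[C@H](O[Si](CC)(CC)CC)C(=O)c2cc(CC=C(C)C)c(O)cc2OC)cc1 | intermediate
15 | lespeflorin C4, (S)-2-hydroxy-1-[4-hydroxy-2-methoxy-5-(3-methylbut-2-enyl)phenyl]-3-(4-methoxyphenyl)propan-1-one | COc1ccc(C[C@H](O)C(=O)c2cc(CC=C(C)C)c(O)cc2OC)cc1 | target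

**Step count**

Total: 9 steps. Longest linear sequence: 6 steps (steps 1, 2, 3, 4, 8, 9); the diene branch contributes steps 5–7.

**Steps most likely to fail**

Step 8. The cycloaddition may be outrun by hydrolysis or protodesilylation of the moisture-sensitive diene, or by stepwise Michael-type oligomerisation of the ynone, because the alkyl group at the diene terminus slows the [4+2]. The fallback abandons the benzannulation and makes the aryl–acyl bond by aryl-metal addition. It sets out from Weinreb amide 4 and returns to the route at 14. Purchased 4-bromo-3-methoxyphenol F1 would be C-prenylated through its sodium phenoxide (NaH, toluene, 1-bromo-3-methylbut-2-ene), which should favour the less hindered ortho carbon and give 4-bromo-5-methoxy-2-(3-methylbut-2-enyl)phenol F2. Deprotonation with n-BuLi and bromine–lithium exchange with t-BuLi (THF, −78 °C) would give lithium 4-lithio-5-methoxy-2-(3-methylbut-2-enyl)phenoxide F3. Its addition to 4 and aqueous work-up would deliver 14, which then continues through step 9.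

Step 6. Acylation of the ketene acetal with an enolisable acid chloride may suffer from HCl-induced cleavage of the acylketene acetal to a β-keto ester, from polymerisation of the ketene acetal, or from over-acylation. The fallback introduces the prenyl unit by enolate alkylation instead of carrying it in the acid chloride. It sets out from 9 and returns at 10. Acylation of 9 with acetyl chloride (Et2O, 0 °C) would give 4,4-dimethoxybut-3-en-2-one F4. Its kinetic lithium enolate (LDA, THF, −78 °C) can only form at the methyl group and would be alkylated there with 1-bromo-3-methylbut-2-ene to give 10.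

Step 4. During the quench the released N,O-dimethylhydroxylamine may add in conjugate fashion to the terminal ynone, and excess Grignard reagent may deprotonate or degrade the product. The fallback reaches the ynone through the alcohol oxidation level, so that no amine is present when the ynone forms. It sets out from 4 and returns at 6. DIBAL-H reduction of 4 (CH2Cl2, −78 °C) would give (S)-3-(4-methoxyphenyl)-2-(triethylsilyloxy)propanal F5. Addition of 5 (THF, −78 °C, aq. NH4Cl quench) would give (4S)-5-(4-methoxyphenyl)-4-(triethylsilyloxy)pent-1-yn-3-ol F6 as a mixture of carbinol epimers, which does not matter because Dess–Martin periodinane (NaHCO3, CH2Cl2) would oxidise both to 6.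

**Further compounds**

F1 | step 8 | 4-bromo-3-methoxyphenol (purchased) | COc1cc(O)ccc1Br
F2 | step 8 | 4-bromo-5-methoxy-2-(3-methylbut-2-enyl)phenol | COc1cc(O)c(CC=C(C)C)cc1Br
F3 | step 8 | lithium 4-lithio-5-methoxy-2-(3-methylbut-2-enyl)phenoxide | [Li]c1cc(CC=C(C)C)c(O[Li])cc1OC
F4 | step 6 | 4,4-dimethoxybut-3-en-2-one | COC(OC)=CC(C)=O
F5 | step 4 | (S)-3-(4-methoxyphenyl)-2-(triethylsilyloxy)propanal | COc1ccc(C[C@H](O[Si](CC)(CC)CC)C=O)cc1
F6 | step 4 | (4S)-5-(4-methoxyphenyl)-4-(triethylsilyloxy)pent-1-yn-3-ol, mixture of C3 epimers | COc1ccc(C[C@H](O[Si](CC)(CC)CC)C(O)C#C)cc1
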